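The isoflavone is disconnected across ring C at O1–C8a and C4–C4a. Because O1 and the carbonyl carbon C4 sit on the adjacent ring A carbons C8a and C4a and both belong to the pyranone ring C, a single C4a–C8a aryne can receive them together. The enol oxygen of an α-formyl arylacetate adds to the aryne and the aryl anion then acylates itself on the neighbouring ester, closing ring C in one operation. The precursors are an ortho-silyl aryl triflate carrying the ring A oxygens plus a removable chlorine at C5 that steers the addition, and the Z-enol of methyl formyl(2,4,5-trimethoxyphenyl)acetate.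

Key step: step 7

Remark (assumption): the α-formyl ester is drawn as its hydrogen-bonded Z-enol; it is assumed to interconvert with the aldehyde tautomer and the E-enol through the common enolate, so the geometry needed for ring closure is available under the basic conditions of the key step.

Design notes:
- The aldehyde-to-phenol conversion is run with a peracid (Baeyer–Villiger), because the para oxygen is already benzylated and an alkaline peroxide Dakin reaction needs a free hydroxyl.
- Silicon is placed between the triflate and the chlorine because that carbon is the one reached by bromination of the phenol and silyl migration.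
- Benzyl is kept on the C6 oxygen because it leaves on the same catalyst that removes the chlorine.
- In the last step the amine is added only after the benzyl ether is gone, since amines retard O-debenzylation on Pd/C but are needed to drive C–Cl cleavage.

Step 1
Reactants: 1 5-chlorovanillin (3-chloro-4-hydroxy-5-methoxybenzaldehyde); 2 benzyl bromide
Product: 3 4-(benzyloxy)-3-chloro-5-methoxybenzaldehyde
Conditions: K2CO3, DMF, 60 °C
Reagents that add atoms: none
Why: Williamson ether synthesis; the phenol, acidified by the para formyl group and the ortho chlorine, is fully deprotonated by K2CO3 and its phenoxide should displace bromide from the benzylic carbon.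

Step 2
Reactants: 3 4-(benzyloxy)-3-chloro-5-methoxybenzaldehyde
Product: 5 4-(benzyloxy)-3-chloro-5-methoxyphenol, via aryl formate 4 (not isolated)
Conditions: mCPBA, CH2Cl2, 0 °C to rt; then K2CO3 (cat.), MeOH, rt
Reagents that add atoms: mCPBA (3-chloroperoxybenzoic acid), O=C(OO)c1cccc(Cl)c1
Why: Baeyer–Villiger oxidation; in the peracid adduct of this electron-rich aldehyde the para-alkoxyaryl group should migrate in preference to hydride to give aryl formate 4, which mild base in methanol transesterifies to the phenol.

Step 3
Reactants: 5 4-(benzyloxy)-3-chloro-5-methoxyphenol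
Product: 6 4-(benzyloxy)-2-bromo-3-chloro-5-methoxyphenol
Conditions: NBS (1.0 equiv), MeCN, −20 °C to 0 °C
Reagents that add atoms: N-bromosuccinimide, O=C1CCC(=O)N1Br
Why: Electrophilic aromatic bromination of an activated phenol; of the two free positions ortho to the hydroxyl, C2 is also para to the methoxy group and is not screened by the in-plane methoxy methyl, so substitution should occur there, in line with the known tendency of 5-halovanillin-type rings to brominate para to methoxy next to the halogen.

Step 4
Reactants: 6 4-(benzyloxy)-2-bromo-3-chloro-5-methoxyphenol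
Product: 9 4-(benzyloxy)-3-chloro-5-methoxy-2-(trimethylsilyl)phenyl trifluoromethanesulfonate, via trimethylsilyl ether 7 (not isolated), via lithium phenoxide 8 (not isolated)
Conditions: HMDS, THF, 65 °C, then evaporation; n-BuLi, THF, −100 °C to −78 °C; Tf2O, −100 °C to rt
Reagents that add atoms: hexamethyldisilazane, C[Si](C)(C)N[Si](C)(C)C; trifluoromethanesulfonic anhydride, O=S(=O)(OS(=O)(=O)C(F)(F)F)C(F)(F)F
Why: O-Silylation followed by bromine–lithium exchange sets up an anionic 1,3 O-to-C silyl shift (retro-Brook rearrangement), an intramolecular transfer that at −100 °C should outrun both loss of LiCl from the ortho-chloro aryllithium and exchange at the C–Cl bond, and the lithium phenoxide so formed is trapped by Tf2O as the aryl triflate.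

Step 5
Reactants: 10 2,4,5-trimethoxyacetophenone (1-(2,4,5-trimethoxyphenyl)ethan-1-one)
Product: 11 methyl 2-(2,4,5-trimethoxyphenyl)acetate
Conditions: PhI(OAc)2, H2SO4, HC(OMe)3–MeOH, 60 °C
Reagents that add atoms: methanol, CO
Why: Oxidative 1,2-aryl migration with the trivalent iodine reagent PhI(OAc)2; in acidic trimethyl orthoformate the ketone is converted to its methyl enol ether, which is attacked at CH2 by the iodane, and the electron-rich trimethoxyphenyl group then shifts onto that carbon as iodobenzene leaves, giving the methyl ester after work-up.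

Step 6
Reactants: 11 methyl 2-(2,4,5-trimethoxyphenyl)acetate; 12 methyl formate
Product: 14 methyl (Z)-3-hydroxy-2-(2,4,5-trimethoxyphenyl)acrylate, via sodium enolate 13 (not isolated)
Conditions: NaH, THF, 0 °C to rt; then 1 M HCl, 0 °C
Reagents that add atoms: none
Why: Crossed Claisen condensation; the ester enolate of 11 is formylated by methyl formate, which cannot enolise, and the equilibrium is pulled forward by deprotonation to the stabilised enolate 13, which on acidification should give the hydrogen-bonded Z-enol 14 (in equilibrium with its aldehyde tautomer).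

Step 7
Reactants: 9 4-(benzyloxy)-3-chloro-5-methoxy-2-(trimethylsilyl)phenyl trifluoromethanesulfonate; 14 methyl (Z)-3-hydroxy-2-(2,4,5-trimethoxyphenyl)acrylate
Product: 17 6-(benzyloxy)-5-chloro-7-methoxy-3-(2,4,5-trimethoxyphenyl)-4H-chromen-4-one, via aryne 15 (not isolated), via aryl anion 16 (not isolated)
Conditions: CsF (4 equiv), THF, 65 °C
Reagents that add atoms: none
Why: Proposed new method: fluoride removes the silyl group of 9 with loss of triflate to give aryne 15 and also deprotonates enol 14; the formyl-derived enolate oxygen adds to C8a, the aryne carbon remote from chlorine, which places the negative charge of 16 on C4a beside the inductively stabilising C5 chlorine. That anion attacks the cis-disposed ester carbonyl in a 6-exo-trig acyl substitution that expels methoxide, so the C8a–O1 and C4a–C4 bonds are made and ring C is closed in one event. The closest known reaction type is the CsF-mediated annulation of arynes with salicylate esters that gives xanthones, of which this is the vinylogous, enol-based version. No stereocenter is formed. Two selectivities are needed: the direction of addition, which the C5 chlorine should secure through the known distortion of 3-haloarynes, and O-arylation over C-arylation with a Z enolate, which the fully substituted, aryl-shielded enolate carbon and the cesium-bridged U-shaped enolate should favour. The outcome is a prediction and carries the main risk of the route.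

Step 8
Reactants: 17 6-(benzyloxy)-5-chloro-7-methoxy-3-(2,4,5-trimethoxyphenyl)-4H-chromen-4-one
Product: 19 6-hydroxy-7-methoxy-3-(2,4,5-trimethoxyphenyl)-4H-chromen-4-one, via chlorophenol 18 (not isolated)
Conditions: H2 (1 atm), 10% Pd/C, THF–MeOH, rt; then Et3N, H2 (1 atm), rt
Reagents that add atoms: none
Why: Heterogeneous catalytic hydrogenolysis; the aryl benzyl ether should be cleaved first under neutral conditions, after which Et3N switches on hydrodechlorination of the C5–Cl bond (activated by the peri carbonyl) by taking up HCl, while the trisubstituted vinylogous-ester double bond of ring C is expected to be reduced far more slowly at 1 atm.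

Compound list
1 | 5-chlorovanillin (3-chloro-4-hydroxy-5-methoxybenzaldehyde) | COc1cc(C=O)cc(Cl)c1O | starting material
2 | benzyl bromide | BrCc1ccccc1 | starting material
3 | 4-(benzyloxy)-3-chloro-5-methoxybenzaldehyde | COc1cc(C=O)cc(Cl)c1OCc1ccccc1 | intermediate
4 | 4-(benzyloxy)-3-chloro-5-methoxyphenyl formate | COc1cc(OC=O)cc(Cl)c1OCc1ccccc1 | intermediate
5 | 4-(benzyloxy)-3-chloro-5-methoxyphenol | COc1cc(O)cc(Cl)c1OCc1ccccc1 | intermediate
6 | 4-(benzyloxy)-2-bromo-3-chloro-5-methoxyphenol | COc1cc(O)c(Br)c(Cl)c1OCc1ccccc1 | intermediate
7 | [4-(benzyloxy)-2-bromo-3-chloro-5-methoxyphenoxy]trimethylsilane | COc1cc(O[Si](C)(C)C)c(Br)c(Cl)c1OCc1ccccc1 | intermediate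
8 | lithium 4-(benzyloxy)-3-chloro-5-methoxy-2-(trimethylsilyl)phenolate | COc1cc([O-])c([Si](C)(C)C)c(Cl)c1OCc1ccccc1.[Li+] | intermediate
9 | 4-(benzyloxy)-3-chloro-5-methoxy-2-(trimethylsilyl)phenyl trifluoromethanesulfonate | COc1cc(OS(=O)(=O)C(F)(F)F)c([Si](C)(C)C)c(Cl)c1OCc1ccccc1 | intermediate
10 | 2,4,5-trimethoxyacetophenone (1-(2,4,5-trimethoxyphenyl)ethan-1-one) | CC(=O)c1cc(OC)c(OC)cc1OC | starting material
11 | methyl 2-(2,4,5-trimethoxyphenyl)acetate | COC(=O)Cc1cc(OC)c(OC)cc1OC | intermediate
12 | methyl formate | COC=O | starting material
13 | sodium (Z)-3-methoxy-3-oxo-2-(2,4,5-trimethoxyphenyl)prop-1-en-1-olate | [Na+].[O-]/C=C(/c1cc(OC)c(OC)cc1OC)C(=O)OC | intermediate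
14 | methyl (Z)-3-hydroxy-2-(2,4,5-trimethoxyphenyl)acrylate (enol of the α-formyl ester, OH cis to CO2Me) | O/C=C(/c1cc(OC)c(OC)cc1OC)C(=O)OC | intermediate
15 | 4-(benzyloxy)-3-chloro-5-methoxy-1,2-didehydrobenzene (aryne, triple bond at the future C8a–C4a) | COC1=CC#CC(Cl)=C1OCc1ccccc1 | intermediate
16 | cesium 3-(benzyloxy)-2-chloro-4-methoxy-6-{[(Z)-3-methoxy-3-oxo-2-(2,4,5-trimethoxyphenyl)prop-1-en-1-yl]oxy}benzen-1-ide | COC1=CC(O/C=C(/c2cc(OC)c(OC)cc2OC)C(=O)OC)=[C-]C(Cl)=C1OCc1ccccc1.[Cs+] | intermediate
17 | 6-(benzyloxy)-5-chloro-7-methoxy-3-(2,4,5-trimethoxyphenyl)-4H-chromen-4-one | COc1cc2occ(-c3cc(OC)c(OC)cc3OC)c(=O)c2c(Cl)c1OCc1ccccc1 | intermediate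
18 | 5-chloro-6-hydroxy-7-methoxy-3-(2,4,5-trimethoxyphenyl)-4H-chromen-4-one | COc1cc2occ(-c3cc(OC)c(OC)cc3OC)c(=O)c2c(Cl)c1O | intermediate
19 | 6-hydroxy-7-methoxy-3-(2,4,5-trimethoxyphenyl)-4H-chromen-4-one (no stereocenters) | COc1cc2occ(-c3cc(OC)c(OC)cc3OC)c(=O)c2cc1O | target

Total step count: 8.
Longest linear sequence: 6 steps (steps 1, 2, 3, 4, 7, 8); steps 5 and 6 form the second branch, which joins at step 7.

Steps most likely to fail

Step 7 (key step). Three processes may defeat it: arylation of the enolate at carbon instead of oxygen (leading to insertion into the C–CHO bond), protonation or chloride loss of the aryl anion before it reaches the ester, and O-arylation of the E enolate, which cannot close. The fallback builds ring C by the classical deoxybenzoin route, which is known chemistry throughout; it sets out from ester 11 and comes back to the route at target 19, so steps 1–4, 6 and 8 are not needed. Ester 11 is saponified (LiOH, THF–H2O, then acid) to 2-(2,4,5-trimethoxyphenyl)acetic acid F1. F1 then acylates commercial 2-methoxybenzene-1,4-diol (COc1cc(O)ccc1O) in BF3·OEt2 at 85 °C, a Friedel–Crafts acylation para to the methoxy group and ortho to the hydroxyl meta to it, to give 1-(2,5-dihydroxy-4-methoxyphenyl)-2-(2,4,5-trimethoxyphenyl)ethan-1-one F2. F2 is treated with DMF, BF3·OEt2 and MsCl at 70 °C, which formylates the active methylene and cyclodehydrates onto the ortho hydroxyl, to give 19 directly.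

Step 8. Hydrogenation of the C2–C3 double bond of ring C may compete with cleavage of the C–Cl bond, or the chlorine may be removed incompletely. The fallback separates the two cleavages and avoids hydrogen gas; it sets out from 17 and comes back at 19. Homogeneous hydrodechlorination with zerovalent palladium generated from Pd(OAc)2 and XPhos, with HCO2Na in DMF at 80 °C (oxidative addition into the carbonyl-activated C–Cl bond, decarboxylation of formate, reductive elimination) should give 6-(benzyloxy)-7-methoxy-3-(2,4,5-trimethoxyphenyl)-4H-chromen-4-one F3. The benzyl ether of F3 is then cleaved with BCl3 and pentamethylbenzene in CH2Cl2 at −78 °C, conditions that leave methyl ethers and the enone untouched, to give 19.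

Step 3. Bromination may be poorly regioselective (attack at the other ortho position, between hydroxyl and methoxy) or run on to dibromination of the very electron-rich phenol. The fallback introduces bromine before the phenol exists, on the deactivated aldehyde ring, where substitution para to methoxy next to the halogen is the established course for 5-halovanillins; it sets out from 1 and comes back at 6. Compound 1 is brominated (Br2, Fe powder, AcOH, 60 °C) to 2-bromo-3-chloro-4-hydroxy-5-methoxybenzaldehyde F4. F4 is benzylated with 2 (K2CO3, DMF, 60 °C) to 4-(benzyloxy)-2-bromo-3-chloro-5-methoxybenzaldehyde F5. Baeyer–Villiger oxidation of F5 (mCPBA, CH2Cl2) gives 4-(benzyloxy)-2-bromo-3-chloro-5-methoxyphenyl formate F6, which is methanolysed (K2CO3, MeOH) to 6.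

Further compounds
F1 | step 7 | 2-(2,4,5-trimethoxyphenyl)acetic acid | OC(=O)Cc1cc(OC)c(OC)cc1OC
F2 | step 7 | 1-(2,5-dihydroxy-4-methoxyphenyl)-2-(2,4,5-trimethoxyphenyl)ethan-1-one | COc1cc(O)c(C(=O)Cc2cc(OC)c(OC)cc2OC)cc1O
F3 | step 8 | 6-(benzyloxy)-7-methoxy-3-(2,4,5-trimethoxyphenyl)-4H-chromen-4-one | COc1cc2occ(-c3cc(OC)c(OC)cc3OC)c(=O)c2cc1OCc1ccccc1
F4 | step 3 | 2-bromo-3-chloro-4-hydroxy-5-methoxybenzaldehyde | COc1cc(C=O)c(Br)c(Cl)c1O
F5 | step 3 | 4-(benzyloxy)-2-bromo-3-chloro-5-methoxybenzaldehyde | COc1cc(C=O)c(Br)c(Cl)c1OCc1ccccc1
F6 | step 3 | 4-(benzyloxy)-2-bromo-3-chloro-5-methoxyphenyl formate | COc1cc(OC=O)c(Br)c(Cl)c1OCc1ccccc1
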